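The 34% of substrate left in the ochre run at 40.0 min stood above the 28% left in the red run at 25.0 min by more than the scatter, and I built my reckoning on that leftover.

| setting | ochre | red | flask |
|---|---|---|---|
| substrate | 1.5 M | 1.5 M | 1.5 M |
| partner | 1.2 equiv | 1.2 equiv | 1.20 equiv |
| initiator | 0.35 mol% | 0.78 mol% | 0.52 mol% |
| remark | run made earlier | run made earlier |  |
| time |  |  | 50 min |

| run | time / min | product / % | substrate / % |
|---|---|---|---|
| ochre | 4.00 | 11 | 86 |
| ochre | 10.0 | 30 | 71 |
| ochre | 20.0 | 46 | 52 |
| ochre | 30.0 | 60 | 37 |
| ochre | 40.0 | 66 | 34 |
| red | 8.00 | 37 | 65 |
| red | 15.0 | 54 | 47 |
| red | 25.0 | 68 | 28 |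
| red | 30.0 | 77 | 25 |
| red | 40.0 | 84 | 15 |

(scatter of a reading: 1.5 percentage points)

* the product in the flask at 50 min, as a percentage of the substrate charged
* the substrate in the flask at 50 min, as a percentage of the substrate charged

- in percentages every species weighs as the substrate in it: one ended chains counts as two
- steps under discussion: initiator -> 2 initiating radical; 2 first chain carrier -> ended chains; partner -> decomposed reagent; substrate + second chain carrier -> by-product + first chain carrier; partner + first chain carrier -> product + second chain carrier; substrate + initiating radical -> capped initiator + first chain carrier

Taking the chain carriers as settled (the steady state), made as initiator breaks and ended when two first chain carriers meet, I used the bench rule that, with the charges of substrate and partner held, equal substrate comes at equal time multiplied by the square root of the loading. Between the runs the stretch of time, the square root of the ratio of loadings, is 1.49. The rule passed at 30.0 min, where ochre read 37% and red, at 20.1 min, lay near 37.5% between its readings. But red's 25.0 min stretches to 37.2 min, earlier than ochre's last reading, and ochre still lagged there; partner breaking down needs no carrier, so I suspected it of keeping clock time. I therefore read from that one late pair, with its scatter, a drag of 12 percentage points, the substrate points a slower flask with the same charges of substrate and partner lags behind the rule late in a run, per unit of stretch above one: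

substrate = faster run's reading at (time ÷ stretch) + drag × (stretch − one)

From red the flask has a stretch of 1.22, which turns 40.0 min into 48.8 min, close to 50 min, so I reckoned 17.7% of substrate. The forecast came by another road, from decay constants and the finding “so the rate is half order in initiator”: substrate 17.5% (14% to 22%), product 81% (77% to 85%).

The flask gave 19.1% of substrate and 80.6% of product, inside both ranges.

    initiator → 2 initiating radical (k = 1.10 × 10⁻⁴ s⁻¹)
    2 first chain carrier → ended chains (k = 9.00 × 10⁶ L mol⁻¹ s⁻¹)
    partner → decomposed reagent (k = 2.00 × 10⁻⁴ s⁻¹)
    substrate + second chain carrier → by-product + first chain carrier (k = 9600 L mol⁻¹ s⁻¹)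
    partner + first chain carrier → product + second chain carrier (k = 2000 L mol⁻¹ s⁻¹)
    substrate + initiating radical → capped initiator + first chain carrier (k = 12000 L mol⁻¹ s⁻¹)

Those two numbers do not show the partner in the flask, down to 9.95% of its charge beside 0.412 M of decomposed reagent. The neighbouring flask with 0.13 mol% of initiator has a stretch of 1.64 from ochre, which turns 50 min into 30.5 min, beside ochre's reading of 37% at 30.0 min. The drag adds 7.8 points, which makes 44.7%. At 50.0 min that neighbouring flask held 45.5% of substrate and 54.4% of product, with 0.563 M of decomposed reagent.

The numbers in the tables are simulated with made-up constants.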